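**Compound numbers used throughout**

1 methyl 2,4-dimethoxy-6-methylbenzoate · 2 methyl 2,4-dimethoxy-6-(2-methoxy-2-oxoethyl)benzoate · 3 methyl 2,4-dimethoxy-6-(2-oxoethyl)benzoate · 4 undec-10-en-1-ol · 5 triisopropyl(undec-10-en-1-yloxy)silane · 6 diethyl[11-(triisopropylsilyloxy)undecyl]borane · 7 diethylzinc · 8 ethyl[11-(triisopropylsilyloxy)undecyl]zinc · 9 bis[11-(triisopropylsilyloxy)undecyl]zinc · 10 methyl (R)-2-[2-hydroxy-13-(triisopropylsilyloxy)tridecyl]-4,6-dimethoxybenzoate (open-chain adduct, not isolated) · 11 (R)-6,8-dimethoxy-3-[11-(triisopropylsilyloxy)undecyl]-3,4-dihydroisocoumarin · 12 (R)-8-hydroxy-6-methoxy-3-[11-(triisopropylsilyloxy)undecyl]-3,4-dihydroisocoumarin · 13 (R)-8-hydroxy-3-(11-hydroxyundecyl)-6-methoxy-3,4-dihydroisocoumarin (target)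

## Analysis of the target

The target 13 is a 3,4-dihydroisocoumarin in which benzene ring A is fused to δ-lactone ring B. It carries a methoxy group at C6, a free phenol at C8 peri to the lactone carbonyl C1, and at C3 an unbranched eleven-carbon chain (C1'–C11') ending in a primary alcohol. C3 is the only stereocentre; it is R, has no stereochemical partner in the molecule, and must therefore be set by an external chiral controller. Its two carbon substituents, the benzylic C4 methylene and the C1' methylene, are both CH2 groups, so a method that has to tell them apart (reduction of a C3 ketone, for example) has little to work with. The sensitive groups are the lactone (opened by hydroxide or alkoxide), the free phenol and the primary alcohol, and the two phenolic oxygens must end up differently substituted. The difficulty is one of economy rather than complexity: one stereocentre, one ring closure and one long chain should cost as few operations as possible, without building ring A from scratch. The strategy rests on the position of C3: it is a secondary carbinol carbon between C4 and C1', and its oxygen O2 is acylated by C1, which sits ortho on ring A. An aldehyde at C3 can therefore receive the whole chain as a nucleophile at the C3–C1' bond, with a C1 ester placed to capture the new alkoxide and close ring B. A second feature is used at the end: only the C8 oxygen can chelate a Lewis acid together with the C1 carbonyl, so its methyl ether can be cleaved in the presence of the one at C6.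

## Retrosynthetic reasoning

**13 back to 11 (O–Si at C11' and O–CH3 at C8).** The primary alcohol is carried as a triisopropylsilyl ether (12), and the C8 phenol as a methyl ether (11). The silyl ether is chosen because it is inert to organoboron and organozinc chemistry and too bulky to bind a Lewis acid. The methyl ether is chosen because ring A can then be bought fully oxygenated as 1, and because chelation between the C8 oxygen and the C1 carbonyl singles out this ether for cleavage. Demethylation is placed before desilylation, so that any early loss of the silyl group in the Lewis acid step only leads on to 13.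

**11 back to 3 and 9 (C3–C1' and C1–O2).** Cutting the lactone C1–O2 bond reveals hydroxy ester 10. Cutting C3–C1' in 10 gives aldehyde 3, which holds all of ring A, C1, C4 and C3, and dialkylzinc 9, which holds the whole side chain with its protected oxygen. The cut is made here, and not at C3–C4, because addition of the benzylic anion of 1 to a long-chain aldehyde would also build the skeleton but offers no dependable control of C3. A cut at C3–H (ketone reduction) would have to distinguish two methylene groups. In 3, by contrast, the carbonyl carbon carries H on one side and CH2Ar on the other, the situation in which catalytic enantioselective alkylation of aldehydes works best. The forward reaction has to add one alkyl group to one face of the aldehyde, leave the aromatic ester untouched by the organometallic, and then let the alkoxide displace the ester's methoxy group to form the six-membered lactone.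

**3 back to 1 (C4–C3).** The aldehyde carbon C3 is one carbon beyond the benzylic methyl of 1. It is introduced at the ester oxidation level by acylating the lateral (benzylic) anion of 1 with a carbonate ester, giving diester 2, and is then brought to the aldehyde level by partial hydride reduction. The two esters of 2 differ sharply: the new one is an unhindered aliphatic ester, while the aromatic one is flanked by two ortho substituents and conjugated to an electron-rich ring. This difference is what allows a single reduction.

**9 back to 4 and 7 (C–Zn, C–B, O–Si).** Each of the two carbon–zinc bonds of 9 comes from a boron–zinc exchange with one molecule of alkylborane 6, so two molecules of 6 are needed per zinc. The first exchange, between 6 and 7, gives the mixed ethyl(alkyl)zinc 8. The second, between 8 and a further molecule of 6, replaces the remaining ethyl group by the second chain. The C11'–B bond of 6 comes from anti-Markovnikov hydroboration of the terminal alkene of 5, and 5 is the silyl ether of the commercial alkenol 4. All eleven chain carbons and the terminal oxygen are thus bought in one piece, and the nucleophilic carbon is generated without any strongly basic organometallic that would be incompatible with later use beside an ester.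

## Alternatives that were turned down

**Alternative 1:** Ring B is cut at C4a–C4 and O2–C3 at the isocoumarin oxidation level, leading back to 2,4-dimethoxybenzoic acid A2 and the chain-bearing keto sulfoxonium ylide A3. C3 is made stereogenic afterwards by enantioselective hydrogenation of the C3=C4 double bond. In the forward key step A2 and A3 would react under [Cp*RhCl2]2 catalysis. The carboxylate directs metalation of the ortho C–H, the ylide transfers an acylmethyl group to that carbon with loss of its sulfoxide, and the resulting keto acid cyclises with dehydration to 3-[11-(benzyloxy)undecyl]-6,8-dimethoxyisocoumarin A1.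
- For it: A2 has a single free ortho position, so the site of C–H functionalisation is not in question. Ring B and the whole chain arrive in one operation. All intermediates are robust, non-enolisable aromatic compounds, unlike aldehyde 3 and the air-sensitive reagent 9.
- Against it: the stereocentre is deferred to hydrogenation of a trisubstituted, endocyclic enol lactone whose C3 substituent is a plain n-alkyl chain. No binding group sits near C3, the two faces differ only through the flat ring system, and hydrogenolysis of the enol C3–O2 bond can compete. A3 also needs its own sequence from a twelve-carbon ω-oxygenated acid derivative.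
- Comparison: step counts are close, and Alternative 1 is the stronger on robustness of the ring-forming step. The chosen route offers in its place that C3 is fixed in the same step that makes C3–C1', by a catalyst class that performs best with exactly this kind of unbranched aldehyde and whose sense can be inverted by taking the other ligand enantiomer.

**Alternative 2:** Ring A is taken apart across C8–C8a and C4a–C5, giving 1,3-dimethoxy-1-(trimethylsilyloxy)buta-1,3-diene A5 and the chiral alkynoate A6, which already contains C3 as a silyl-protected carbinol. In the forward key step a thermal Diels–Alder reaction joins the nucleophilic diene terminus (future C5) to the β-carbon of the ynoate (future C4a) and the acetal carbon (future C8) to the α-carbon (future C8a). Loss of the alkoxy group from the adduct aromatises it to methyl (R)-2-[13-(tert-butyldimethylsilyloxy)-2-(triethylsilyloxy)tridecyl]-6-hydroxy-4-methoxybenzoate A4, after which desilylation, lactonisation and a final desilylation would follow.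
- For it: the C8 phenol and C6 methyl ether are differentiated by construction, so no selective demethylation is needed. The polarity match fixes the regiochemistry. The stereocentre would come from an epoxide-type building block of secure configuration.
- Against it: a benzene ring that can be bought with the right substituents is built instead. A6 requires a long sequence of its own (chiral epoxide, alkynylation, two protections, carboxylation). β-Alkyl ynoates are sluggish dienophiles that need heating, while A5 is thermally and hydrolytically fragile.
- Comparison: Alternative 2 is stronger in that neither the phenol pattern nor the stereocentre depends on a late selective step. The chosen route offers clearly fewer operations, a purchased ring A, and phenol differentiation by a chelation-directed cleavage that is specific to the peri position.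

**Alternative 3:** Ring A is opened by a retro-aldol between C8a and C4a and ring B at C1–O2, leading to the diketo-dioxinone A8, in which the dioxinone masks both C1 and the C8 oxygen and the chain carries the C3 silyl ether. In the forward key step an amine base triggers aldol addition of the dioxinone CH (C8a) to the C4a ketone and dehydration to the resorcinol ring. Fluoride then frees the C3 alkoxide, which opens the benzodioxinone and forms the lactone, giving (R)-3-[11-(benzyloxy)undecyl]-6,8-dihydroxy-3,4-dihydroisocoumarin A7.
- For it: both rings form in one mild cascade without Lewis acids, and the phenols appear free.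
- Against it: A7 has both phenols free, so a selective O-methylation at C6 is still required. This is feasible because the C8 phenol is hydrogen-bonded, but it is an extra step, as is the final debenzylation. A8 is a sensitive polycarbonyl compound that must be assembled by dianion acylation from a chiral β-silyloxy acyl fragment, which itself needs an asymmetric synthesis. Such intermediates cyclise or tautomerise prematurely.
- Comparison: Alternative 3 is the gentlest in its ring-forming conditions and avoids ether cleavage altogether. The chosen route offers a much shorter, two-fragment convergence from a stable purchased arene, with the stereocentre created catalytically rather than carried through fragile intermediates.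

Key step: step 7

Assumption: the sense of induction known for the titanium bis-triflamide system with simple aldehydes is taken to hold for aldehyde 3, so the (1S,2S) ligand is specified; its enantiomer would be used if the sense proved opposite.

## Route

Step 1
Reactants: 1 methyl 2,4-dimethoxy-6-methylbenzoate
Product: 2 methyl 2,4-dimethoxy-6-(2-methoxy-2-oxoethyl)benzoate
Conditions: LiN(iPr)2 (2.2 equiv), THF, −78 °C; (MeO)2CO, −78 → 0 °C; aq. NH4Cl
Reagents that add atoms: dimethyl carbonate, COC(=O)OC
Why: Lateral lithiation of the ortho-toluate gives a benzylic anion stabilised by the adjacent ester, which is C-acylated by the carbonate (Claisen-type acylation). The second equivalent of base converts the more acidic product into its enolate and so protects it from further acylation.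

Step 2
Reactants: 2 methyl 2,4-dimethoxy-6-(2-methoxy-2-oxoethyl)benzoate
Product: 3 methyl 2,4-dimethoxy-6-(2-oxoethyl)benzoate
Conditions: iBu2AlH (1.05 equiv), toluene, −78 °C; MeOH, then aq. potassium sodium tartrate; used without delay
Reagents that add atoms: none
Why: Partial ester reduction: the aluminium hemiacetal formed at −78 °C is stable until hydrolysis and then releases the aldehyde. The unhindered aliphatic ester reacts, while the aromatic ester, twisted between two ortho substituents and deactivated by two methoxy donors, should be left alone.

Step 3
Reactants: 4 undec-10-en-1-ol
Product: 5 triisopropyl(undec-10-en-1-yloxy)silane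
Conditions: iPr3SiCl, imidazole, DMF, rt
Reagents that add atoms: chlorotriisopropylsilane, CC(C)[Si](Cl)(C(C)C)C(C)C
Why: Standard silylation of a primary alcohol with imidazole as base and nucleophilic catalyst. The bulky silyl ether is inert to boranes, dialkylzincs and Ti(OiPr)4.

Step 4
Reactants: 5 triisopropyl(undec-10-en-1-yloxy)silane
Product: 6 diethyl[11-(triisopropylsilyloxy)undecyl]borane
Conditions: Et2BH (from BH3·SMe2 + 2 BEt3), Et2O, 0 °C → rt; volatiles removed in vacuo, crude 6 divided into two equal portions
Reagents that add atoms: diethylborane, CCBCC
Why: Anti-Markovnikov hydroboration of a monosubstituted alkene places boron on the terminal carbon. The diethylboryl group is chosen because its primary alkyl group exchanges readily with zinc in the next two steps.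

Step 5
Reactants: 6 diethyl[11-(triisopropylsilyloxy)undecyl]borane; 7 diethylzinc
Product: 8 ethyl[11-(triisopropylsilyloxy)undecyl]zinc
Conditions: Et2Zn (neat, 2 equiv), 0 °C, 30 min; BEt3 and spare Et2Zn removed at 0 °C, 0.1 mmHg; crude 8 used at once
Reagents that add atoms: none
Why: Boron–zinc exchange (transmetallation): the primary alkyl group passes from the alkyldiethylborane to zinc in return for an ethyl group, fast at 0 °C in neat Et2Zn, and the excess of 7 together with loss of volatile BEt3 drives it to completion. The residue is the mixed dialkylzinc 8, which may already have begun to redistribute towards 9.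

Step 6
Reactants: 8 ethyl[11-(triisopropylsilyloxy)undecyl]zinc; 6 diethyl[11-(triisopropylsilyloxy)undecyl]borane
Product: 9 bis[11-(triisopropylsilyloxy)undecyl]zinc
Conditions: second portion of 6 (1 equiv), neat, 0 °C → rt, 1 h; BEt3 removed at 0.1 mmHg (twice, toluene coevaporation); residue dissolved in toluene
Reagents that add atoms: none
Why: Second boron–zinc exchange: the ethyl group still on zinc is exchanged for the primary alkyl group of a second molecule of 6, so that two borane molecules supply the two chains of 9. Evaporation of BEt3 pulls the equilibrium towards the involatile dialkylzinc, and any 8 left over redistributes to 9 with loss of volatile 7.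

Step 7
Reactants: 3 methyl 2,4-dimethoxy-6-(2-oxoethyl)benzoate; 9 bis[11-(triisopropylsilyloxy)undecyl]zinc
Product: 11 (R)-6,8-dimethoxy-3-[11-(triisopropylsilyloxy)undecyl]-3,4-dihydroisocoumarin, via open-chain hydroxy ester 10 (not isolated)
Conditions: (1S,2S)-C6H10(NHSO2CF3)2 (8 mol %), Ti(OiPr)4 (2 equiv), 9 (1.5–2 equiv), toluene, −20 °C, slow addition of 3, then rt; aq. NH4Cl; cat. p-TsOH, CH2Cl2, rt if 10 persists
Reagents that add atoms: none
Why: The bis-triflamide and Ti(OiPr)4 form a chiral titanium bis-sulfonamide Lewis acid that binds the aldehyde of 3, and one alkyl group of 9 is passed from zinc through this titanium assembly to the carbonyl carbon, making C3–C1'. The closest known reaction type is the titanium bis-sulfonamide-catalysed enantioselective addition of functionalised dialkylzincs, made by hydroboration and boron–zinc exchange, to unbranched aliphatic aldehydes. The new C3 stereocentre is controlled by the ligand alone: the (1S,2S) enantiomer, mirror image of the ligand that gives (S)-1-phenylpropan-1-ol from benzaldehyde and Et2Zn, should deliver the alkyl group to the Re face, and because the CH2Ar branch outranks the incoming chain this corresponds to R. The metal alkoxide of 10 then attacks the ortho ester carbon C1 in a 6-exo-trig acyl substitution that expels the methoxy group and closes ring B at C1–O2; the titanium alkoxide medium is itself a transesterification catalyst, and the acid treatment closes any material left open. The step needs chemoselectivity for the aldehyde over the aromatic ester, which is secured by the low reactivity of dialkylzincs towards esters and by the two ortho substituents around that ester. It also needs addition to outrun enolisation of the arylacetaldehyde, which the non-basic reagent, the low temperature and the slow addition of 3 favour. The silyl ether is too hindered and too far away to bind titanium, and C3 bears no acidic hydrogen, so its configuration is safe once set.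

Step 8
Reactants: 11 (R)-6,8-dimethoxy-3-[11-(triisopropylsilyloxy)undecyl]-3,4-dihydroisocoumarin
Product: 12 (R)-8-hydroxy-6-methoxy-3-[11-(triisopropylsilyloxy)undecyl]-3,4-dihydroisocoumarin
Conditions: BCl3 (1.5 equiv), CH2Cl2, −78 → 0 °C; aq. NaHCO3
Reagents that add atoms: none
Why: Chelation-directed ether cleavage: BCl3 binds the C1 carbonyl and the peri C8 methoxy oxygen in a six-membered chelate, and chloride removes that methyl group by SN2 attack. The C6 ether has no chelating partner and should stay; any silyl ether lost here only leads on to 13.

Step 9
Reactants: 12 (R)-8-hydroxy-6-methoxy-3-[11-(triisopropylsilyloxy)undecyl]-3,4-dihydroisocoumarin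
Product: 13 (R)-8-hydroxy-3-(11-hydroxyundecyl)-6-methoxy-3,4-dihydroisocoumarin
Conditions: HF·pyridine, THF, 0 °C → rt
Reagents that add atoms: none
Why: Fluoride-driven cleavage of the primary silyl ether through the strong Si–F bond. The mildly acidic medium leaves the lactone, the phenol and C3 untouched.

## Compound list

1 | methyl 2,4-dimethoxy-6-methylbenzoate | COC(=O)c1c(C)cc(OC)cc1OC | starting material
2 | methyl 2,4-dimethoxy-6-(2-methoxy-2-oxoethyl)benzoate | COC(=O)Cc1cc(OC)cc(OC)c1C(=O)OC | intermediate
3 | methyl 2,4-dimethoxy-6-(2-oxoethyl)benzoate | COC(=O)c1c(OC)cc(OC)cc1CC=O | intermediate
4 | undec-10-en-1-ol | C=CCCCCCCCCCO | starting material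
5 | triisopropyl(undec-10-en-1-yloxy)silane | C=CCCCCCCCCCO[Si](C(C)C)(C(C)C)C(C)C | intermediate
6 | diethyl[11-(triisopropylsilyloxy)undecyl]borane | CCB(CC)CCCCCCCCCCCO[Si](C(C)C)(C(C)C)C(C)C | intermediate
7 | diethylzinc | CC[Zn]CC | starting material
8 | ethyl[11-(triisopropylsilyloxy)undecyl]zinc | CC[Zn]CCCCCCCCCCCO[Si](C(C)C)(C(C)C)C(C)C | intermediate
9 | bis[11-(triisopropylsilyloxy)undecyl]zinc | CC(C)[Si](OCCCCCCCCCCC[Zn]CCCCCCCCCCCO[Si](C(C)C)(C(C)C)C(C)C)(C(C)C)C(C)C | intermediate
10 | methyl (R)-2-[2-hydroxy-13-(triisopropylsilyloxy)tridecyl]-4,6-dimethoxybenzoate (formed as its metal alkoxide, not isolated) | COC(=O)c1c(OC)cc(OC)cc1C[C@H](O)CCCCCCCCCCCO[Si](C(C)C)(C(C)C)C(C)C | intermediate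
11 | (R)-6,8-dimethoxy-3-[11-(triisopropylsilyloxy)undecyl]-3,4-dihydroisocoumarin | COc1cc(OC)c2c(c1)C[C@@H](CCCCCCCCCCCO[Si](C(C)C)(C(C)C)C(C)C)OC2=O | intermediate
12 | (R)-8-hydroxy-6-methoxy-3-[11-(triisopropylsilyloxy)undecyl]-3,4-dihydroisocoumarin | COc1cc(O)c2c(c1)C[C@@H](CCCCCCCCCCCO[Si](C(C)C)(C(C)C)C(C)C)OC2=O | intermediate
13 | (R)-8-hydroxy-3-(11-hydroxyundecyl)-6-methoxy-3,4-dihydroisocoumarin | COc1cc(O)c2c(c1)C[C@@H](CCCCCCCCCCCO)OC2=O | target

## Step count and least certain steps

Total step count: 9. Longest linear sequence: 7 steps (4 → 5 → 6 → 8 → 9 → 11 → 12 → 13, steps 3 to 9). The arene branch (1 → 2 → 3, steps 1 and 2) joins at step 7.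

**Step 7 (key step).** Three processes could undermine it.
- Facial selectivity could erode if the ortho ester and methoxy oxygens of 3 compete with the chiral ligand for titanium or zinc, or if uncatalysed background addition becomes significant.
- The arylacetaldehyde could enolise under Lewis acid, leading to self-condensation or to cyclisation of the enol oxygen onto the neighbouring ester.
- Ethyl could be transferred in competition with the chain if ethylzinc species survive step 6.

Fallback, setting out from 3 and returning at 11: the carbinol is set by allylboration, whose closed six-membered transition state is insensitive to the ester and is non-basic. Aldehyde 3 is treated with B-allyldiisopinocampheylborane prepared from (−)-α-pinene (the enantiomer of the reagent that gives the R alcohol from benzaldehyde; Et2O, −78 °C; NaBO3 work-up, then cat. p-TsOH) to give (R)-3-allyl-6,8-dimethoxy-3,4-dihydroisocoumarin F1. Cross-metathesis of F1 with triisopropyl(dec-9-en-1-yloxy)silane F2 (from dec-9-en-1-ol, iPr3SiCl, imidazole), using second-generation Grubbs catalyst in CH2Cl2 at 40 °C, gives (R)-6,8-dimethoxy-3-[11-(triisopropylsilyloxy)undec-2-en-1-yl]-3,4-dihydroisocoumarin F3 as an E/Z mixture of no consequence. Hydrogenation (H2, Pd/C, EtOAc) then gives 11.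

**Step 2.** The most likely failure is over-reduction: collapse of the aluminium hemiacetal before quench allows a second hydride delivery, and the resulting primary alcohol would lactonise onto the aromatic ester. Loss of the enolisable aldehyde during purification is the second concern.

Fallback, setting out from 2 and returning at 3: the unhindered ester of 2 is converted selectively with MeNH(OMe)·HCl and AlMe3 (CH2Cl2, 0 °C → rt) into methyl 2,4-dimethoxy-6-{2-[methoxy(methyl)amino]-2-oxoethyl}benzoate F4. Its reduction with iBu2AlH (THF, −78 °C) stops at a chelated tetrahedral intermediate and releases 3 only on aqueous work-up.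

**Step 6 (with step 5).** The second boron–zinc exchange may stop short. Ligand redistribution of 8 during the evaporations sheds volatile 7, which can leave part of the second portion of 6 unexchanged, and boron species may be carried over if BEt3 is not completely removed. The reagent would then contain residual ethylzinc groups, mixed organometallics and achiral Lewis acids that lower both conversion and selectivity in step 7.

Fallback, setting out from 5 and returning at 9, avoiding boron in the reagent altogether: hydroboration–oxidation of 5 (9-borabicyclo[3.3.1]nonane, THF; NaOH, H2O2) gives 11-(triisopropylsilyloxy)undecan-1-ol F5. Iodination (I2, PPh3, imidazole, CH2Cl2) gives (11-iodoundecyloxy)triisopropylsilane F6. Iodine–zinc exchange of F6 with 7 (neat excess of 7, cat. CuI, 50 °C; two molecules of F6 per zinc), followed by evaporation of the volatiles, gives 9.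

**Step 1.** Proton transfer from the newly formed, more acidic diester to unreacted benzylic anion, and Claisen-type attack of that anion on the ester of a second molecule, can limit conversion and complicate purification.

Fallback, setting out from 1 and returning at 2: the lateral anion (LiN(iPr)2, THF, −78 °C) is quenched with CO2 instead, giving 2-[3,5-dimethoxy-2-(methoxycarbonyl)phenyl]acetic acid F7. Its carboxylate is neither an acid towards the anion nor an acylating agent, and it is separated by simple extraction. O-Methylation (MeI, K2CO3, DMF) then gives 2.

## Further compounds

F1 | step 7 | (R)-3-allyl-6,8-dimethoxy-3,4-dihydroisocoumarin | COc1cc(OC)c2c(c1)C[C@@H](CC=C)OC2=O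
F2 | step 7 | triisopropyl(dec-9-en-1-yloxy)silane | C=CCCCCCCCCO[Si](C(C)C)(C(C)C)C(C)C
F3 | step 7 | (R)-6,8-dimethoxy-3-[11-(triisopropylsilyloxy)undec-2-en-1-yl]-3,4-dihydroisocoumarin (E/Z mixture) | COc1cc(OC)c2c(c1)C[C@@H](CC=CCCCCCCCCO[Si](C(C)C)(C(C)C)C(C)C)OC2=O
F4 | step 2 | methyl 2,4-dimethoxy-6-{2-[methoxy(methyl)amino]-2-oxoethyl}benzoate | CON(C)C(=O)Cc1cc(OC)cc(OC)c1C(=O)OC
F5 | step 6 | 11-(triisopropylsilyloxy)undecan-1-ol | OCCCCCCCCCCCO[Si](C(C)C)(C(C)C)C(C)C
F6 | step 6 | (11-iodoundecyloxy)triisopropylsilane | ICCCCCCCCCCCO[Si](C(C)C)(C(C)C)C(C)C
F7 | step 1 | 2-[3,5-dimethoxy-2-(methoxycarbonyl)phenyl]acetic acid | COC(=O)c1c(OC)cc(OC)cc1CC(=O)O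
A1 | alternative 1 | 3-[11-(benzyloxy)undecyl]-6,8-dimethoxyisocoumarin | COc1cc(OC)c2c(c1)C=C(CCCCCCCCCCCOCc3ccccc3)OC2=O
A2 | alternative 1 | 2,4-dimethoxybenzoic acid | COc1ccc(C(=O)O)c(OC)c1
A3 | alternative 1 | 13-(benzyloxy)-1-[dimethyl(oxo)-λ6-sulfanylidene]tridecan-2-one | CS(C)(=O)=CC(=O)CCCCCCCCCCCOCc1ccccc1
A4 | alternative 2 | methyl (R)-2-[13-(tert-butyldimethylsilyloxy)-2-(triethylsilyloxy)tridecyl]-6-hydroxy-4-methoxybenzoate | COC(=O)c1c(O)cc(OC)cc1C[C@@H](CCCCCCCCCCCO[Si](C)(C)C(C)(C)C)O[Si](CC)(CC)CC
A5 | alternative 2 | 1,3-dimethoxy-1-(trimethylsilyloxy)buta-1,3-diene | C=C(OC)C=C(OC)O[Si](C)(C)C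
A6 | alternative 2 | methyl (R)-16-(tert-butyldimethylsilyloxy)-5-(triethylsilyloxy)hexadec-2-ynoate | COC(=O)C#CC[C@@H](CCCCCCCCCCCO[Si](C)(C)C(C)(C)C)O[Si](CC)(CC)CC
A7 | alternative 3 | (R)-3-[11-(benzyloxy)undecyl]-6,8-dihydroxy-3,4-dihydroisocoumarin | Oc1cc(O)c2c(c1)C[C@@H](CCCCCCCCCCCOCc3ccccc3)OC2=O
A8 | alternative 3 | 6-[(R)-17-(benzyloxy)-2,4-dioxo-6-(triethylsilyloxy)heptadecyl]-2,2-dimethyl-4H-1,3-dioxin-4-one | CC1(C)OC(=O)C=C(CC(=O)CC(=O)C[C@@H](CCCCCCCCCCCOCc2ccccc2)O[Si](CC)(CC)CC)O1
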